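**Retrosynthetic overview**

1. The target is an A/B cis-fused labdane-type acid. On ring A, the oxygen-bearing carbon C19 (on C4), C6 (on C5) and C9 (on C10) all lie on the α face, opposite 4-Me, H5 and 10-Me. The strategy rests on this: an enone hung on O19 can add C6 and C9 only cis across a C5=C10 olefin.
2. Late disconnections: the O19 acetate, the C3 ketal and the C15 ester are unmasked last; C13=C14 (Z) comes from syn addition of Me2CuLi to a C13≡C14 ynoate; C8=C17 from ketone methylenation; C9–C11 from α′-allylation of a ring B 6-en-8-one.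
3. Ring B (last ring formed): C6–C7 by intramolecular aldol condensation, after retro-aldol release of C6–C9 from a cyclobutane.
4. Key disconnection: C5–C6 and C9–C10 by intramolecular [2+2] photocycloaddition of a β-alkoxy enone tethered through O19; a tetrahydrofuran and a cyclobutane (both temporary) close together.
5. Ring A (first ring) comes from 2-methoxy-5-methylbenzoic acid by auxiliary-controlled Birch reduction–methylation, which sets C4.

Key step: step 6

Remark: skeleton atoms carry labdane numbers (the oxygenated carbon on C4 is called C19; β is the face of the C10 methyl). The Birch reduction–methylation of the 2-methoxybenzamide of (R)-2-(methoxymethyl)pyrrolidine is assumed to place the methyl group anti to the methoxymethyl arm of the chelated amide enolate and so give the (S) quaternary carbon; if the opposite sense operates, the (S)-auxiliary is used with no other change.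

**Route**

Step 1
Reactants: 1 2-methoxy-5-methylbenzoic acid; 2 (R)-2-(methoxymethyl)pyrrolidine
Product: 4 (2-methoxy-5-methylphenyl)[(2R)-2-(methoxymethyl)pyrrolidin-1-yl]methanone, via acid chloride 3 (not isolated)
Conditions: (COCl)2, DMF (2 mol%), CH2Cl2, 0 °C to rt; then 2, Et3N, 0 °C to rt
Reagents that add atoms: none
Why: acylation of the secondary amine by the acid chloride (Schotten–Baumann type amide formation) is routine and leaves the auxiliary stereocentre untouched.

Step 2
Reactants: 4 benzamide; 5 iodomethane
Product: 7 [(1S)-2-methoxy-1,5-dimethylcyclohexa-2,5-dien-1-yl][(2R)-2-(methoxymethyl)pyrrolidin-1-yl]methanone, via potassium amide enolate 6 (not isolated)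
Conditions: K (2.2 equiv), NH3(l)–THF, t-BuOH (1.0 equiv), −78 °C; then MeI (5, excess), −78 °C
Reagents that add atoms: none
Why: Schultz-type asymmetric Birch reduction–alkylation, in which the arene is reduced at the ipso and para carbons, one equivalent of t-BuOH protonates the para carbon to leave the chelated potassium amide enolate, and MeI should attack the enolate face anti to the methoxymethyl arm, which sets the quaternary carbon (C4 of the target) as S.

Step 3
Reactants: 7 cyclohexadiene amide
Product: 8 [(1R)-2-methoxy-1,5-dimethylcyclohexa-2,5-dien-1-yl]methanol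
Conditions: LiNH2BH3 (4 equiv, from BH3·NH3 and LiN(i-Pr)2), THF, 0 °C to rt; aq NaOH work-up
Reagents that add atoms: none
Why: lithium amidotrihydroborate (Myers reduction) should reduce the hindered tertiary amide to the primary alcohol with C–N cleavage, while the enol ether and both olefins are inert to hydride and survive the basic work-up; the quaternary centre cannot epimerise.

Step 4
Reactants: 8 dienyl alcohol
Product: 9 [(6R)-6,8-dimethyl-1,4-dioxaspiro[4.5]dec-7-en-6-yl]methanol
Conditions: HOCH2CH2OH (5 equiv), TsOH·H2O (2 mol%), THF, 0 °C to rt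
Reagents that add atoms: ethane-1,2-diol OCCO
Why: acid-catalysed acetal exchange, in which C-protonation of the methyl enol ether gives the C3 oxocarbenium ion that the diol captures as the dioxolane, as in the ketalisation of Birch products of anisoles, so that the C5=C10 olefin stays out of conjugation.

Step 5
Reactants: 9 ketal alcohol; 10 but-3-yn-2-one
Product: 11 (3E)-4-{[(6R)-6,8-dimethyl-1,4-dioxaspiro[4.5]dec-7-en-6-yl]methoxy}but-3-en-2-one
Conditions: PMe3 (10 mol%), CH2Cl2, 0 °C to rt
Reagents that add atoms: none
Why: phosphine-catalysed oxa-Michael addition of an alcohol to an ynone (the phosphonium allenolate deprotonates the alcohol, and alkoxide addition–elimination follows) should give the E β-alkoxy enone even from a neopentyl alcohol.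

Step 6
Reactants: 11 β-alkoxy enone
Product: 12 cyclobutane photoadduct (9-acetyl-3,3-ethylenedioxy tricycle in which the C5–C6–C9–C10 cyclobutane and the C4–C19–O–C6–C5 tetrahydrofuran are cis-fused to ring A on the α face; 4-Me, H5 and 10-Me β; acetyl trans to O on the four-membered ring)
Conditions: hν (300 nm, Pyrex), acetone (solvent and triplet sensitiser), 5 mM, degassed, 15 °C
Reagents that add atoms: none
Why: Proposed new method: energy transfer from triplet acetone should populate the twisted triplet π,π* state of the β-alkoxy enone, whose β-carbon C6 bonds first to C5 of the ring A olefin and leaves a triplet 1,4-biradical (α-acyl radical at C9, tertiary radical at C10) that closes C9–C10 after spin inversion; an acyclic vinylogous ester hung on oxygen has not been used in this role. The closest known reactions are the de Mayo enone–olefin photocycloaddition and the intramolecular [2+2] photocycloadditions of acyclic vinylogous amides and of cyclic 3-alkenyloxy enones. The tetrahydrofuran closes by 5-exo-trig attack of C6 on C5 (rule of five for a three-atom tether) and the cyclobutane by 4-exo recombination of the C9 and C10 radical centres. C5 and C10 are set by the tether, since O19 sits on the α face of ring A and can deliver C6 and C9 only to that face, cis to each other and anti to 4-Me and 10-Me; C6 follows from the enforced cis fusion of the five-membered ring, and C9 (acetyl exo, trans to O) is erased in step 7. The step needs straight and not crossed regiochemistry, which the five-membered first closure secures, and cycloaddition must outrun decay of the acyclic triplet, which is helped because the E and Z isomers return to the same triplet and are recycled under sensitisation.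

Step 7
Reactants: 12 cyclobutane photoadduct
Product: 15 keto ether (3,3-ethylenedioxy-6α,19-epoxy-8-oxo cis-decalin; 4-Me H5 H6 and 10-Me β), via keto lactol 13 (not isolated), via hydroxy enone 14 (not isolated)
Conditions: 0.2 M HCl, THF–H2O (4:1), 0 °C to rt; then KOH, MeOH, 0 °C to rt (same flask)
Reagents that add atoms: none
Why: the photoadduct is a donor–acceptor cyclobutane (ether oxygen on C6, acyl group on C9), so protonation of the ketone should release the C6–C9 bond in a retro-aldol (de Mayo type) fragmentation with water trapping the oxocarbenium ion as the lactol before H5 can be lost; hydroxide then drives the intramolecular aldol condensation of the methyl ketone carbon C7 onto the C6 aldehyde (six-membered ring B), and the freed C19 hydroxyl re-adds to the enone (5-exo oxa-Michael), with the cis relation of C5 and C10 from step 6 kept.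

Step 8
Reactants: 15 keto ether
Product: 17 silyl ether enone (19-tert-butyldimethylsilyloxy-3,3-ethylenedioxy cis-fused 6-en-8-one; 4-Me H5 and 10-Me β), via bis-silyl dienol ether 16 (not isolated)
Conditions: TBSOTf (3 equiv), Et3N (5 equiv), CH2Cl2, −20 to 0 °C; then 0.5 M aq HCl–THF, 0 °C, 10 min
Reagents that add atoms: tert-butyldimethylsilyl trifluoromethanesulfonate CC(C)(C)[Si](C)(C)OS(=O)(=O)C(F)(F)F
Why: silyl triflate–amine β-elimination (retro-oxa-Michael) of a β-alkoxy ketone, in which the C7 silyl enol ether expels the silylated ether oxygen from C6 and kinetic α′ deprotonation gives the 2-silyloxydiene, whose enol silyl ether alone is hydrolysed by brief cold acid; no stereocentre is touched and the C19 oxygen leaves protected, so it cannot re-add to the enone.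

Step 9
Reactants: 17 silyl ether enone; 18 allyl bromide
Product: 20 9β-allyl enone (allyl cis to 10-Me and H5), via lithium dienolate 19 (not isolated)
Conditions: LiN(i-Pr)2 (1.1 equiv), THF, −78 °C; then allyl bromide (18, 3 equiv), DMPU, −78 to −30 °C
Reagents that add atoms: none
Why: kinetic deprotonation of an enone by LiN(i-Pr)2 occurs at the α′ carbon C9, and SN2 allylation of the cross-conjugated dienolate should take place on the convex β face of the cis-fused bicycle, anti to ring A (C1 pseudoaxial on C10), which places the allyl group cis to 10-Me and H5 as the target requires.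

Step 10
Reactants: 20 9β-allyl enone
Product: 21 9β-allyl 8-ketone (C6 and C7 saturated)
Conditions: [(Ph3P)CuH]6 (Stryker's reagent, 0.4 equiv), toluene, H2O (5 equiv), rt
Reagents that add atoms: none
Why: copper hydride conjugate reduction adds hydride to C6 of the enone only (isolated olefins are inert) and the copper enolate is protonated at C7, so the C9 centre next to the ketone is not exposed to base.

Step 11
Reactants: 21 9β-allyl 8-ketone
Product: 22 8(17)-methylene diene
Conditions: Cp2TiMe2 (3 equiv), toluene, 70 °C, dark
Reagents that add atoms: dimethyltitanocene C[Ti](C)(C1C=CC=C1)C1C=CC=C1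
Why: Petasis methylenation (thermally generated Cp2Ti=CH2) converts hindered enolisable ketones to exocyclic olefins under non-basic conditions, so C9 keeps its configuration.

Step 12
Reactants: 22 8(17)-methylene diene
Product: 24 C13 primary alcohol (3-hydroxypropyl chain on C9), via alkyl(disiamyl)borane 23 (not isolated)
Conditions: Sia2BH (1.3 equiv, from BH3·THF and 2-methylbut-2-ene), THF, 0 °C; then NaOH, H2O2, 0 °C to rt
Reagents that add atoms: hydrogen peroxide OO
Why: disiamylborane hydroborates a monosubstituted vinyl group anti-Markovnikov much faster than a hindered 1,1-disubstituted exocyclic olefin, and oxidation of the C–B bond gives the primary alcohol.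

Step 13
Reactants: 24 C13 primary alcohol
Product: 25 C13 aldehyde
Conditions: Dess–Martin periodinane, NaHCO3, CH2Cl2, rt
Reagents that add atoms: none
Why: Dess–Martin oxidation of a primary alcohol stops at the aldehyde under buffered conditions that leave the silyl ether, the ketal and the olefin alone.

Step 14
Reactants: 25 C13 aldehyde
Product: 26 terminal alkyne (C13≡C14)
Conditions: dimethyl (1-diazo-2-oxopropyl)phosphonate, K2CO3, MeOH, 0 °C to rt
Reagents that add atoms: dimethyl (1-diazo-2-oxopropyl)phosphonate COP(=O)(OC)C(=[N+]=[N-])C(C)=O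
Why: Ohira–Bestmann (Seyferth–Gilbert) homologation, in which the diazomethylphosphonate anion formed in methanol adds to the aldehyde and the alkylidene carbene rearranges to the terminal alkyne, adds C14 under mild base.

Step 15
Reactants: 26 terminal alkyne
Product: 28 methyl ynoate (C13≡C14–C15O2Me), via lithium acetylide 27 (not isolated)
Conditions: n-BuLi, THF, −78 °C; then ClCO2Me, −78 to 0 °C
Reagents that add atoms: methyl chloroformate COC(Cl)=O
Why: deprotonation of the terminal alkyne and C-acylation of the lithium acetylide with a chloroformate give the ynoate; the silyl ether and the ketal are inert to the acetylide.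

Step 16
Reactants: 28 methyl ynoate
Product: 30 methyl (13Z)-enoate, via alkenyl(methyl)cuprate 29 (not isolated)
Conditions: Me2CuLi (1.5 equiv, from CuI and 2 MeLi), THF, −78 °C; MeOH then aq NH4Cl at −78 °C
Reagents that add atoms: lithium dimethylcuprate [Li+].C[Cu-]C
Why: syn carbocupration of the ynoate at −78 °C followed by protonation of the alkenylcuprate with retention puts the new methyl group cis to H14 and therefore C12 cis to the ester, which is the 13Z geometry.

Step 17
Reactants: 30 methyl (13Z)-enoate
Product: 31 (13Z)-enoic acid (silyl ether and ketal retained)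
Conditions: LiOH·H2O, THF–MeOH–H2O, 40 °C; then 0.5 M HCl to pH 4, 0 °C
Reagents that add atoms: lithium hydroxide [Li+].[OH-]
Why: saponification (acyl–oxygen cleavage) of the methyl ester; the silyl ether and the ketal are stable to hydroxide and to brief cold acidification, and no acetate is yet present to compete.

Step 18
Reactants: 31 (13Z)-enoic acid
Product: 32 hydroxy keto acid (C3 ketone and C19 hydroxyl free)
Conditions: 1 M aq HCl–THF (1:1), rt to 40 °C
Reagents that add atoms: water O
Why: dilute aqueous acid hydrolyses the dioxolane through its oxocarbenium ion and cleaves the primary silyl ether in one operation; the β-hydroxy ketone cannot dehydrate because C4 is quaternary, and the exocyclic olefin is expected to tolerate dilute acid at this temperature.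

Step 19
Reactants: 32 hydroxy keto acid
Product: 34 target acid CNP0243698.1, via mixed anhydride 33 (not isolated)
Conditions: Ac2O, pyridine, DMAP (5 mol%), CH2Cl2, rt; then H2O–THF, rt
Reagents that add atoms: acetic anhydride CC(=O)OC(C)=O
Why: DMAP-catalysed acetylation of the primary alcohol; the carboxylic acid is converted at the same time to the mixed acetic anhydride, which water hydrolyses back to the acid on work-up while the neopentyl acetate stays.

**Compound list**

1 | 2-methoxy-5-methylbenzoic acid | COc1ccc(C)cc1C(=O)O | starting material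
2 | (R)-2-(methoxymethyl)pyrrolidine | COC[C@H]1CCCN1 | starting material
3 | 2-methoxy-5-methylbenzoyl chloride | COc1ccc(C)cc1C(Cl)=O | intermediate (not isolated)
4 | (2-methoxy-5-methylphenyl)[(2R)-2-(methoxymethyl)pyrrolidin-1-yl]methanone | COC[C@H]1CCCN1C(=O)c1cc(C)ccc1OC | intermediate
5 | iodomethane | CI | starting material
6 | potassium amide enolate of the 1,4-dihydrobenzamide (exocyclic enolate on the 2-methoxy-5-methylcyclohexa-2,5-diene ring) | COC[C@H]1CCCN1C([O-])=C1C=C(C)CC=C1OC.[K+] | intermediate (not isolated)
7 | [(1S)-2-methoxy-1,5-dimethylcyclohexa-2,5-dien-1-yl][(2R)-2-(methoxymethyl)pyrrolidin-1-yl]methanone | CC1=C[C@](C)(C(=O)N2CCC[C@@H]2COC)C(OC)=CC1 | intermediate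
8 | [(1R)-2-methoxy-1,5-dimethylcyclohexa-2,5-dien-1-yl]methanol | CC1=C[C@](C)(CO)C(OC)=CC1 | intermediate
9 | [(6R)-6,8-dimethyl-1,4-dioxaspiro[4.5]dec-7-en-6-yl]methanol | CC1=C[C@](C)(CO)C2(OCCO2)CC1 | intermediate
10 | but-3-yn-2-one | CC(=O)C#C | starting material
11 | (3E)-4-{[(6R)-6,8-dimethyl-1,4-dioxaspiro[4.5]dec-7-en-6-yl]methoxy}but-3-en-2-one | CC1=C[C@](C)(CO/C=C/C(C)=O)C2(OCCO2)CC1 | intermediate
12 | cyclobutane photoadduct: 9-acetyl-3,3-ethylenedioxy tricycle, cyclobutane C5–C6–C9–C10 and tetrahydrofuran C4–C19–O–C6–C5 cis-fused to ring A on the α face; 4-Me, H5, 10-Me β; acetyl trans to O | C[C@@]12CCC3(OCCO3)[C@@]4(C)CO[C@@H]([C@@H]1C(C)=O)[C@@H]24 | intermediate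
13 | keto lactol: ring A ketal with a 2-oxopropyl group on C10 (α) and a cis-fused 2-hydroxytetrahydrofuran across C4–C5 (C6 lactol, both anomers) | CC(=O)C[C@@]1(C)CCC2(OCCO2)[C@@]3(C)COC(O)[C@@H]13 | intermediate (not isolated)
14 | hydroxy enone: 19-hydroxy-3,3-ethylenedioxy cis-fused 6-en-8-one; 4-Me, H5, 10-Me β | O=C1C=C[C@H]2[C@](C)(CCC3(OCCO3)[C@@]2(C)CO)C1 | intermediate (not isolated)
15 | keto ether: 3,3-ethylenedioxy-6α,19-epoxy-8-oxo cis-decalin; 4-Me, H5, H6, 10-Me β | C[C@@]12CCC3(OCCO3)[C@@]4(C)CO[C@@H](CC(=O)C1)[C@@H]24 | intermediate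
16 | bis-silyl dienol ether: 8,19-bis(tert-butyldimethylsilyloxy)-3,3-ethylenedioxy cis-fused 6,8-diene | C[C@]12CCC3(OCCO3)[C@@](C)(CO[Si](C)(C)C(C)(C)C)[C@H]1C=CC(O[Si](C)(C)C(C)(C)C)=C2 | intermediate (not isolated)
17 | silyl ether enone: 19-(tert-butyldimethylsilyloxy)-3,3-ethylenedioxy cis-fused 6-en-8-one; 4-Me, H5, 10-Me β | O=C1C=C[C@H]2[C@](C)(CCC3(OCCO3)[C@@]2(C)CO[Si](C)(C)C(C)(C)C)C1 | intermediate
18 | allyl bromide | C=CCBr | starting material
19 | lithium dienolate of 17 (C6=C7–C8(OLi)=C9) | C[C@]12CCC3(OCCO3)[C@@](C)(CO[Si](C)(C)C(C)(C)C)[C@H]1C=CC([O-])=C2.[Li+] | intermediate (not isolated)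
20 | 9β-allyl enone (allyl cis to 10-Me and H5) | O=C1C=C[C@H]2[C@](C)(CCC3(OCCO3)[C@@]2(C)CO[Si](C)(C)C(C)(C)C)[C@H]1CC=C | intermediate
21 | 9β-allyl 8-ketone | O=C1CC[C@H]2[C@](C)(CCC3(OCCO3)[C@@]2(C)CO[Si](C)(C)C(C)(C)C)[C@H]1CC=C | intermediate
22 | 8(17)-methylene diene (9β-allyl) | C=C1CC[C@H]2[C@](C)(CCC3(OCCO3)[C@@]2(C)CO[Si](C)(C)C(C)(C)C)[C@H]1CC=C | intermediate
23 | alkyl(disiamyl)borane at C13 | C=C1CC[C@H]2[C@](C)(CCC3(OCCO3)[C@@]2(C)CO[Si](C)(C)C(C)(C)C)[C@H]1CCCB(C(C)C(C)C)C(C)C(C)C | intermediate (not isolated)
24 | C13 primary alcohol (9β-3-hydroxypropyl) | C=C1CC[C@H]2[C@](C)(CCC3(OCCO3)[C@@]2(C)CO[Si](C)(C)C(C)(C)C)[C@H]1CCCO | intermediate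
25 | C13 aldehyde | C=C1CC[C@H]2[C@](C)(CCC3(OCCO3)[C@@]2(C)CO[Si](C)(C)C(C)(C)C)[C@H]1CCC=O | intermediate
26 | terminal alkyne (9β-but-3-ynyl) | C=C1CC[C@H]2[C@](C)(CCC3(OCCO3)[C@@]2(C)CO[Si](C)(C)C(C)(C)C)[C@H]1CCC#C | intermediate
27 | lithium acetylide of 26 | C=C1CC[C@H]2[C@](C)(CCC3(OCCO3)[C@@]2(C)CO[Si](C)(C)C(C)(C)C)[C@H]1CCC#[C-].[Li+] | intermediate (not isolated)
28 | methyl ynoate (C13≡C14–CO2Me) | C=C1CC[C@H]2[C@](C)(CCC3(OCCO3)[C@@]2(C)CO[Si](C)(C)C(C)(C)C)[C@H]1CCC#CC(=O)OC | intermediate
29 | lithium alkenyl(methyl)cuprate (Cu on C14, cis to the new C13 methyl) | C=C1CC[C@H]2[C@](C)(CCC3(OCCO3)[C@@]2(C)CO[Si](C)(C)C(C)(C)C)[C@H]1CC/C(C)=C(\C(=O)OC)[Cu-]C.[Li+] | intermediate (not isolated)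
30 | methyl (13Z)-enoate (silyl ether, ketal) | C=C1CC[C@H]2[C@](C)(CCC3(OCCO3)[C@@]2(C)CO[Si](C)(C)C(C)(C)C)[C@H]1CC/C(C)=C\C(=O)OC | intermediate
31 | (13Z)-enoic acid (silyl ether, ketal) | C=C1CC[C@H]2[C@](C)(CCC3(OCCO3)[C@@]2(C)CO[Si](C)(C)C(C)(C)C)[C@H]1CC/C(C)=C\C(=O)O | intermediate
32 | hydroxy keto acid (19-hydroxy-3-oxo, 13Z) | C=C1CC[C@H]2[C@](C)(CCC(=O)[C@@]2(C)CO)[C@H]1CC/C(C)=C\C(=O)O | intermediate
33 | mixed acetic anhydride of the 19-acetate | C=C1CC[C@H]2[C@](C)(CCC(=O)[C@@]2(C)COC(C)=O)[C@H]1CC/C(C)=C\C(=O)OC(C)=O | intermediate (not isolated)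
34 | CNP0243698.1: cis-fused 19-acetoxy-3-oxo-8(17),13Z-dien-15-oic acid; 4β-Me, 4α-CH2OAc, 5β-H, 10β-Me, 9β side chain | C=C1CC[C@H]2[C@](C)(CCC(=O)[C@@]2(C)COC(C)=O)[C@H]1CC/C(C)=C\C(=O)O | target

**Step count**

Total: 19 steps. Longest linear sequence: 19 steps (fully linear from 1).

**Steps most likely to fail**

Step 6 (proposed new method). The acyclic enone triplet may decay by E/Z isomerisation faster than it adds to the trisubstituted olefin, the Z isomer may lose a hydrogen from the O–CH2 group by 1,6-transfer, or the 1,4-biradical may revert. The fallback replaces the photocycloaddition by a thermal type 1 intramolecular Diels–Alder reaction and sets out from 11. LiN(SiMe3)2 and TBSCl (THF–DMPU, −78 °C) should convert the methyl ketone to the 1-alkoxy-3-silyloxybutadiene F1. Heating in toluene (about 200 °C, sealed tube, BHT) should add the diene termini C6 and C9 to C5 and C10 from the α face, again dictated by the O19 tether, and give the cycloadduct silyl enol ether F2. Mild aqueous acid hydrolyses F2 to keto ether 15, where the route is rejoined; a C6 epimer of F2 would converge at 17 after step 8.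

Step 9. Alkylation next to the quaternary C10 may be slow enough for proton transfer and over-alkylation to compete, and facial selectivity on the dienolate may be incomplete. The fallback is a decarboxylative Tsuji allylation from 17. LiN(SiMe3)2 then allyl chloroformate (THF, −78 °C) should give the allyl dienyl carbonate F6. Pd(PPh3)4 (zerovalent palladium, THF, rt) should ionise F6 to a π-allyl/enolate pair that recombines at C9 to give 20; a chiral phosphinooxazoline ligand on palladium could reinforce the β-face preference.

Step 8. The silyl triflate may ionise the C3 dioxolane in competition with the C6–O bond, or may only silylate the enol without elimination. The fallback never forms the ether bridge and sets out from keto lactol 13, isolated after the acid stage of step 7. K2CO3 in MeOH at 0 °C should stop the intramolecular aldol addition at the ketol diol F3. TBSCl and imidazole (DMF, 0 °C) should silylate the primary C19 hydroxyl selectively to give the mono-silyl ketol F4. MsCl and Et3N (CH2Cl2, 0 °C to rt) convert the C6 hydroxyl to the mesylate F5, which eliminates in the same flask to enone 17, so that a free C19 hydroxyl and the enone never coexist.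

**Further compounds**

F1 | step 6 | (E)-1-alkoxy-3-(tert-butyldimethylsilyloxy)buta-1,3-diene tethered through O19 to ring A | CC1=C[C@](C)(CO/C=C/C(=C)O[Si](C)(C)C(C)(C)C)C2(OCCO2)CC1
F2 | step 6 | Diels–Alder adduct, 8-silyl enol ether (C7=C8) of keto ether 15 | C[C@@]12CCC3(OCCO3)[C@@]4(C)CO[C@@H](C=C(O[Si](C)(C)C(C)(C)C)C1)[C@@H]24
F3 | step 8 | ketol diol: 6,19-dihydroxy-3,3-ethylenedioxy cis-fused 8-ketone | O=C1CC(O)[C@H]2[C@](C)(CCC3(OCCO3)[C@@]2(C)CO)C1
F4 | step 8 | mono-silyl ketol: 19-(tert-butyldimethylsilyloxy)-6-hydroxy 8-ketone | O=C1CC(O)[C@H]2[C@](C)(CCC3(OCCO3)[C@@]2(C)CO[Si](C)(C)C(C)(C)C)C1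
F5 | step 8 | C6 mesylate of F4 | O=C1CC(OS(C)(=O)=O)[C@H]2[C@](C)(CCC3(OCCO3)[C@@]2(C)CO[Si](C)(C)C(C)(C)C)C1
F6 | step 9 | allyl dienyl carbonate of 17 (carbonate on O8 of the 6,8-diene) | C[C@]12CCC3(OCCO3)[C@@](C)(CO[Si](C)(C)C(C)(C)C)[C@H]1C=CC(OC(=O)OCC=C)=C2
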